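One percent here means one percent of the substrate charged, so what counts in a flask is how much target is made and how much of that stays.

| flask | substrate | reagent | initiator | temperature | remark | time |
|---|---|---|---|---|---|---|
| ash | 0.052 M | 0.264 M | 22 mM | 45 °C | run made earlier |  |
| larch | 0.50 M | 0.264 M | 22 mM | 65 °C | run made earlier |  |
| elm | 0.22 M | 0.28 M | 22 mM | 45 °C | run made earlier |  |
| east | 0.60 M | 0.0600 M | 22 mM | 50 °C |  | 4.0 d |
| south | 0.060 M | 0.120 M | 22 mM | 50 °C |  | 4.0 d |
| north-west | 0.060 M | 0.800 M | 22 mM | 80 °C |  | 4.0 d |
| south-east | 0.22 M | 0.264 M | 22 mM | 80 °C |  | 4.0 d |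
| north | 0.22 M | 0.264 M | 22 mM | 50 °C |  | 4.0 d |

ash run (percent of the substrate charged)

| time / d | target / % | substrate / % |
|---|---|---|
| 0.625 | 53.7 | 0 |
| 1.25 | 35.3 | 0 |
| 1.67 | 29.1 | 0 |
| 2.50 | 22.2 | 0.1 |
| 3.00 | 19.8 | 0 |
| 4.00 | 18.3 | 0.1 |

larch run (percent of the substrate charged)

| time / h | target / % | substrate / % |
|---|---|---|
| 8.00 | 7.1 | 71.7 |
| 15.0 | 7.6 | 67.7 |
| 20.0 | 7.2 | 66.7 |
| 30.0 | 7.5 | 65.3 |
| 50.0 | 8.0 | 64.1 |

elm run (percent of the substrate charged)

| time / d | target / % | substrate / % |
|---|---|---|
| 0.333 | 8.9 | 84.8 |
| 0.625 | 13.9 | 73.5 |
| 1.04 | 18.4 | 61.9 |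
| 2.00 | 20.9 | 42.9 |
| 4.00 | 19.0 | 24.9 |

(readings scatter by 0.3 percentage points)

- the analysis behind the earlier runs scatters by 0.3 percentage points, standard deviation

* the flasks put in order of amount of target, in percent of the substrate charged, best first, at 4.0 d (east / south / north-west / south-east / north)
* the amount of target, in percent of the substrate charged of the flask you put first, at 4.0 d
* the amount of target, in percent of the substrate charged of the flask you put last, at 4.0 d

Ash has 0% substrate left at its first reading, yet its target keeps falling and levels off above zero. We read this as target draining into something and coming back. Two amounts then matter: the target made and the plateau.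

We take the last ash reading as a first plateau. The excess over it gives a half-life of 0.591 d. Going round once more, the excess shrinks by a factor 0.0397 up to the last reading, so the plateau is 17.6% and the half-life 0.608 d.

Elm's first reading shows substrate used at 0.100 M/d, so ash's charge lasts about 0.518 d. Running the excess back to the middle of that time gives 72.4% made. The ratio of plateau to target made, 0.243, is the staying share.

The asked time is longer than this half-life, so we expect thermodynamic rather than kinetic control: target is the share times what was made.

Larch's flat 8.0%, on 35.9% of substrate used and with ash's yield, gives a share of 0.308, higher than in ash. We therefore put north-west first, at 22.3% or more, since its charge of 0.060 M is less than the 0.180 M larch turned. East has the lowest ratio of reagent to substrate, 10.0%, so we put it last. Were the target made in east equal to that ratio, ash's share would leave 2.43%, and we take this as the upper end of our estimate for east. The others we place near elm's 19.0%.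

The forecast gave south > north > south-east > north-west > east, with 32% first and 3.5% last, holding that “excess reagent destroys it”.

The flasks give north-west > south-east > north > south > east, with 32.6% first and 1.37% last.

    initiator → 2 initiating radical (k = 0.00100 /min, Ea = 108 kJ/mol)
    substrate + initiating radical → capped initiator + first chain carrier (k = 1.00 × 10⁵ /M/min, Ea = 45.0 kJ/mol)
    reagent + first chain carrier → target + second chain carrier (k = 5400 /M/min, Ea = 52.0 kJ/mol)
    substrate + second chain carrier → by-product + first chain carrier (k = 3.00 × 10⁵ /M/min, Ea = 44.0 kJ/mol)
    2 first chain carrier → ended chains A (k = 9.00 × 10⁷ /M/s, Ea = 15.0 kJ/mol)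
    2 second chain carrier → ended chains B (k = 9.00 × 10⁶ /M/s, Ea = 25.0 kJ/mol)
    2 substrate → self-condensation product (k = 7.50 × 10⁻⁶ /M/min, Ea = 77.0 kJ/mol)
    target ⇌ isomer of the product (K = 2.70, k = 0.00110 /min, Ea = 108 kJ/mol, ΔH = −17.0 kJ/mol)
    (constants at 50 °C)

North-west holds 84.1% as target plus isomer of the product, and its relaxation half-life of 0.211 h is shorter than the time. Ash's share would leave 20.4% there, and our reckoning said 22.3%, but north-west's own share is 0.388. The neighbour is north-west run at 105 °C, with 0% substrate left. It holds 81.7% as the pair, its share is 0.482, and its target stands at 39.4%.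

Readings and results were computed for an exercise, noise included.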